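- I work in hours of half-life: a Z molecule in the flask has two clocks, one for meeting Q and giving X, one for a side exit that needs no Q.

| setting | zeta | eta | alpha | flask |
|---|---|---|---|---|
| Z | 0.30 M | 0.30 M | 0.15 M | 0.30 M |
| Q | 0.075 M | 0.11 M | 0.15 M | 0.150 M |
| remark | run made earlier | run made earlier | run made earlier |  |
| time |  |  |  | 8.0 h |

- zeta (time / h: X / %, Z / %): 0.250: 4.3, 84.2; 0.667: 8.0, 64.6; 1.33: 9.5, 43.9; 2.00: 12.3, 30.7; 3.00: 11.9, 21.0; 4.00: 12.0, 13.0; 5.00: 11.5, 9.8
- eta (time / h: X / %, Z / %): 0.250: 6.6, 82.0; 0.667: 11.4, 60.8; 1.33: 15.1, 40.4; 2.00: 16.1, 28.0; 3.00: 16.5, 17.7; 4.00: 16.8, 12.2; 5.00: 17.3, 9.3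
- alpha (time / h: X / %, Z / %): 1.00: 16.7, 43.2; 2.00: 18.1, 20.8; 3.00: 16.4, 12.5; 4.00: 13.7, 8.2; 5.00: 11.7, 5.6

(readings scatter by 0.5 percentage points)

- the analysis behind the earlier runs scatters by 0.5 percentage points, standard deviation
- a reading or a percentage of X counts all its forms, free or not

- equivalents of Q to Z, everything else as given, that leave most X at 8.0 h
- the amount of X then, in percent of the Z charged
- the amount of X with the amounts as given

- At the first zeta reading, X is 0.272 of the Z lost. At the first eta reading, with more Q, it is 0.367.
- At a given level of Q, the exit through Q is pseudo-first-order. So I divide the side share by the X share and multiply by Q, which gives 0.201 M from zeta and 0.190 M from eta.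
- I carry their mean, 0.195 M, as the even level: the level of Q at which Z takes either exit equally often.
- From eta, the side clock is 1.38 h. At the flask's charge the Q clock is 1.80 h, slower.
- So Z starts with a chance of 0.434 at the Q exit, and I expect less than that overall, as Q falls. An even start needs 0.651 equivalents.
- The forecast says “most Z leaves by a Q-independent side path”, as I do. It gives 19%, and a best charge of 0.55 equiv with 19.5%, below my even charge.
- The flask gives 20.7%. Its best charge is 0.925 equiv, with 26.3%.

    Q + X → G + L (k = 0.236 /M/min)
    D ⇌ X, rate k2*(cs2 - [X]) while solid is left; crystals form when [X] > cs2 (solubility = 7.50 mM, k = 1.86 /min)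
    Z + Q → X + L (k = 0.0501 /M/min)
    Z ⇌ J (K = 11.0, k = 0.00810 /min)
    Z + X → E (k = 0.0186 /M/min)

- The low solubility of X is the main reason for the flask's amount: without it, 20.7% becomes 3.70%. D, the solid form counted in X, holds 18.2% of the Z charged at 8.00 h.
- The scheme's forward constants put the even level at 0.162 M, not my 0.195 M, so the flask's start chance is 0.481, not 0.434.
- A second flask with 0.18 M of Z has the same Q charge and so the same start chance of 0.481; at 8.00 h its X, G and E hold 40.9% of the Z charged, with X at 10.9% and G at 27.5%.

Readings and results are calculated for an exercise.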